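Moles per litre per hour is the unit in which the charge and the enzyme can be set against each other, and that comparison is what we carry through these flasks. In each flask, starting material is dosed steadily into enzyme, which turns it into product.

| flask | starting material | enzyme | remark | time |
|---|---|---|---|---|
| winter | 0.076 M (fed, over 4.0 h) | 24 µM | run made earlier |  |
| dusk | 0.17 M (fed, over 4.0 h) | 24 µM | run made earlier |  |
| noon | 0.29 M (fed, over 4.0 h) | 24 µM | run made earlier |  |
| midnight | 0.10 M (fed, over 4.0 h) | 31 µM | run made earlier |  |
| south-west | 0.10 M (fed, over 4.0 h) | 24 µM |  | 12 h |
| north-east | 0.10 M (fed, over 4.0 h) | 40 µM |  | 12 h |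
| south-east | 0.20 M (fed, over 4.0 h) | 100 µM |  | 12 h |
| north-west | 0.10 M (fed, over 2.0 h) | 24 µM |  | 12 h |
| east | 0.10 M (fed, over 4.0 h) | 8.0 µM |  | 12 h |
| south | 0.30 M (fed, over 2.5 h) | 100 µM |  | 12 h |

| run | time / h | product / % | starting material / % |
|---|---|---|---|
| winter | 0.833 | 0.4 | 19.3 |
| winter | 2.00 | 2.4 | 47.1 |
| winter | 4.00 | 6.9 | 91.4 |
| winter | 6.00 | 14.7 | 82.0 |
| dusk | 0.500 | 0 | 13.4 |
| dusk | 1.00 | 1.2 | 24.0 |
| dusk | 2.50 | 4.4 | 59.3 |
| dusk | 6.00 | 12.1 | 87.8 |
| noon | 0.833 | 0.9 | 22.1 |
| noon | 2.00 | 3.5 | 49.6 |
| noon | 4.00 | 6.1 | 94.0 |
| noon | 6.00 | 8.0 | 90.1 |
| midnight | 0.500 | 0 | 12.7 |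
| midnight | 1.00 | 0 | 25.1 |
| midnight | 2.50 | 3.7 | 58.6 |
| midnight | 6.00 | 19.4 | 80.5 |

(readings scatter by 1 percentage point)

1. the flasks put in order of amount of product, in percent of the starting material charged, best first, at 12 h (south-west / north-east / south-east / north-west / east / south)
2. the amount of product, in percent of the starting material charged of the flask you put first, at 12 h
3. the amount of product, in percent of the starting material charged of the flask you put last, at 12 h

First we read what the enzyme does. Take the product gained between two late readings, in moles per litre per hour, and divide by the enzyme concentration. This gives a rate constant of a simple kind, the turnover frequency. The dusk run gives 156 h⁻¹ while its starting material goes from 0.101 M to 0.149 M. The midnight run gives 145 h⁻¹ while its starting material goes from 0.0586 M to 0.0805 M. Each is a difference of two readings of scatter 1 percentage point, and the dusk difference is 7.7 points, so the two do not differ beyond their scatter. We therefore take one reading, 150 h⁻¹, and treat the rate as zero order over this range.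

Now divide the enzyme's rate by the rate at which the whole charge would have to go to be turned over by 12 h, and the hours cancel. In south-west the enzyme manages 3.61 mM h⁻¹ against a need of 8.33 mM h⁻¹, so the ratio is 0.433. We call this the keeping-up ratio. The ratio for south-east is 0.902, and for east it is 0.144. With 0.721 for north-east, 0.601 for south and 0.433 for north-west, every ratio is below one.

With a zero-order rate running from the start, the ratio is itself our product share: 90.2 % for south-east, 72.1 % for north-east, 60.1 % for south, 43.3 % for north-west, 43.3 % for south-west and 14.4 % for east. The dosing time does not enter this reckoning, so north-west and south-west come out alike. The midnight run shows the weak point: at 1.00 h it read 0 % product, less than the 4.66 % this rate gives from the start.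

The forecast, which unlike us places south above north-east, reads south-east > south > north-east > north-west > south-west > east, with 75 % on top and 12 % last, and it warns: “South against north-east is the least certain placing”.

The flasks stand south-east > south > north-east > north-west > south-west > east, with south-east at 81.0 % and east at 12.7 %. At the end of its feed, at 4.00 h, east holds 97.1 % starting material against 2.86 % product. Our keeping-up ratio for east, 14.4 % as a share, stands above the 12.7 % that flask holds. One further flask is like east but with 14.0 µM of enzyme. Its ratio is 0.252, and that flask holds 21.5 % product at 12.0 h.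

    starting material + enzyme → product + enzyme, rate k1*[starting material]^1.5*[enzyme]/(1 + ([starting material]/Kh1)^1.5) (0.0633 M, k = 15100 M⁻¹·⁵ h⁻¹)

All runs stem from a simulated flask from invented constants.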